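**Assumptions**
- The SMILES has 18 chain-type carbons before the ring-closure digit, and the 18th is a ring carbon. The side chain is therefore n-heptadecyl (C17), and the target is 3-heptadecyl-2-hydroxy-5-methoxy-1,4-benzoquinone, C24H40O4.
- The molecule has no stereocentres and no stereogenic alkene. It is achiral, so no enantiomer control is needed.
- Heptadecanal is treated as a catalogue chemical.

## Retrosynthetic overview
1. No ring is formed. The quinone ring is bought intact as 2,5-dihydroxy-1,4-benzoquinone.
2. Last disconnection: the C5–OMe bond. It comes from regioselective acid-catalysed methanolysis of the unhindered vinylogous acid OH of the 3-alkyl-2,5-dihydroxyquinone.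
3. First disconnection: the C3–C1' bond. It comes from a three-component organocatalytic reductive alkylation of the quinone with heptadecanal and Hantzsch ester.
4. Order: C-alkylation first, which makes the two OH groups different. O-methylation second, so the substrate controls which OH reacts.

## Route

**Step 1**
- **Reactants:** 1, 2,5-dihydroxy-1,4-benzoquinone (2.0 equiv); 2, heptadecanal (1.0 equiv)
- **Product:** 3, 3-heptadecyl-2,5-dihydroxy-1,4-benzoquinone
- **Conditions:** L-proline (20 mol %), Hantzsch ester (diethyl 2,6-dimethyl-1,4-dihydropyridine-3,5-dicarboxylate, 1.1 equiv), CH2Cl2, 25 °C, 12–24 h. Filter off excess 1, then purify on SiO2 or recrystallise from EtOH.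
- **Reagents that add atoms:** heptadecanal (compound 2), CCCCCCCCCCCCCCCCC=O, supplies all 17 carbons and its oxygen leaves as water. The Hantzsch ester gives only hydrogen.
- **Why:** This is a Knoevenagel condensation followed by transfer hydrogenation (organocatalytic three-component reductive alkylation).
  - The proline iminium of 2 condenses at the nucleophilic enol carbon C3 of the vinylogous acid, giving a very electrophilic quinone methide.
  - The Hantzsch ester reduces this intermediate by conjugate hydride transfer faster than it reduces the electron-rich quinone.
  - Excess symmetric 1 suppresses 3,6-dialkylation.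
  - No stereocentre is created.

**Step 2**
- **Reactants:** 3, 3-heptadecyl-2,5-dihydroxy-1,4-benzoquinone
- **Product:** 4, Irisoquin B (3-heptadecyl-2-hydroxy-5-methoxy-1,4-benzoquinone)
- **Conditions:** MeOH/CHCl3 (3:1), conc. H2SO4 (cat.), 50 °C, 2–4 h. Stop when 3 is consumed. Aqueous work-up, then recrystallise from MeOH or purify on SiO2.
- **Reagents that add atoms:** methanol, CO
- **Why:** This is a Fischer-type etherification of a vinylogous carboxylic acid, by conjugate addition of MeOH and elimination of water.
  - It occurs only at C5, whose neighbour C6 carries H.
  - C2–OH is flanked by the C17 chain and is sterically and electronically deactivated, as 3-alkyl-2-hydroxyquinones are known to resist acid/ROH etherification.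
  - The reaction therefore stops at the 5-monomethyl ether.
  - The alkyl chain and the quinone are inert to these conditions, and no stereocentre is involved.

## Compound list

| No. | Name | SMILES | Role |
|---|---|---|---|
| 1 | 2,5-dihydroxy-1,4-benzoquinone | OC1=CC(=O)C(O)=CC1=O | starting material |
| 2 | heptadecanal | CCCCCCCCCCCCCCCCC=O | starting material |
| 3 | 3-heptadecyl-2,5-dihydroxy-1,4-benzoquinone (C23H38O4) | CCCCCCCCCCCCCCCCCC1=C(O)C(=O)C=C(O)C1=O | intermediate |
| 4 | Irisoquin B, 3-heptadecyl-2-hydroxy-5-methoxy-1,4-benzoquinone (C24H40O4, achiral) | CCCCCCCCCCCCCCCCCC1=C(O)C(=O)C=C(OC)C1=O | target |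

## Summary
- **Total step count:** 2
- **Longest linear sequence:** 2

**Most likely failure points.** The route has only two steps, so the third entry is a second, independent failure mode of Step 1.

1. **Step 2: regioselectivity or over-methylation** (2-OMe isomer or the 2,5-dimethyl ether).
   - Fallback: reverse the order of events so the C–C bond formation fixes the regiochemistry.
   - Mono-saponify commercial 2,5-dimethoxy-1,4-benzoquinone with 1 equiv aq. NaOH. The resulting anion resists a second hydrolysis and gives 2-hydroxy-5-methoxy-1,4-benzoquinone.
   - Run the proline/Hantzsch ester reductive alkylation with 2 on this compound. Only the enol carbon C3 next to the free OH is nucleophilic, so 4 forms directly.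

2. **Step 1: 3,6-dialkylation or poor conversion**, because 1 is poorly soluble.
   - Fallback: use an aryl-lithium alkylation on the protected, reduced ring.
   - Treat 1,2,4,5-tetramethoxybenzene with n-BuLi (1 equiv, directed ortho-lithiation), then 1-bromoheptadecane.
   - Oxidise with CAN to 3-heptadecyl-2,5-dimethoxy-1,4-benzoquinone.
   - Hydrolyse both methyl ethers fully (acid or NaOH) to 3, then rejoin at Step 2.

3. **Step 1: aldehyde quality or self-aldol, or Hantzsch ester being consumed by the quinone.**
   - Fallback: a radical C–H alkylation that needs neither aldehyde nor hydride donor.
   - Carry out a Jacobsen–Torssell (Minisci-type) decarboxylative alkylation of 1 with stearic acid, AgNO3 (cat.) and (NH4)2S2O8 in MeCN/H2O at 70 °C.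
   - The C18 acid gives the heptadecyl radical, which adds to the quinone C–H and gives 3 directly. The yield is lower but the inputs are very cheap.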